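**Retrosynthetic overview**

- The strategy rests on ring C, a 1,3,4,5-tetraoxygenated benzene: C1 carries the ether oxygen to B6 and lies meta to the C3 and C5 hydroxyls, and C4 carries the ether oxygen to D1 and sits between those two hydroxyls.
- Ring C is disconnected into a two-carbon piece (C1, C2: the ethynyl ether on B6 of the A–B dimer) and a four-carbon piece (C3–C6: a 3-ethoxy-4-aryloxycyclobutenone on D1 of the D–E–F trimer). A cyclobutenone–ynol ether benzannulation joins them, so neither ether at ring C needs an aryl ether coupling.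
- The D–E–F phenol comes from two rounds of Ullmann coupling of a phenol with a bromobenzaldehyde followed by Baeyer–Villiger conversion of CHO into OH. It is then carried through the aryloxyacetic acid and its chloride to the aryloxyketene, which adds ethoxyacetylene.
- The A–B phenol comes from one such round on a formylated bromotrimethoxybenzene. Trichloroethylene and n-BuLi then turn it into the ynol ether.
- Rings A, B, D, E and F are bought as aromatics. Ring C is the only ring made, and it is made last; BBr3 then frees all hydroxyls.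

Key step: step 13

Assumption: the target has no stereocentre, so the cyclobutenone is used as the racemate; the three bromoarenes, 2,4,6-trimethoxyphenol and ethoxyacetylene (as a hexane solution) are taken as purchasable.

**Route**

Step 1
Reactants: 1 3,4,5-trimethoxyphenol; 2 4-bromo-3,5-dimethoxybenzaldehyde
Product: 3 3,5-dimethoxy-4-(3,4,5-trimethoxyphenoxy)benzaldehyde
Conditions: CuI (10 mol %), picolinic acid (20 mol %), K3PO4, DMSO, 90 °C, Ar
Reagents that add atoms: none
Why: Ullmann diaryl ether coupling, in which the para-formyl group activates the doubly ortho-methoxylated bromide and the phenol is unhindered and electron-rich.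

Step 2
Reactants: 3 3,5-dimethoxy-4-(3,4,5-trimethoxyphenoxy)benzaldehyde
Product: 5 3,5-dimethoxy-4-(3,4,5-trimethoxyphenoxy)phenol, via aryl formate 4 (not isolated)
Conditions: mCPBA, CH2Cl2, 0 °C to rt; then K2CO3, MeOH, rt
Reagents that add atoms: mCPBA (3-chloroperoxybenzoic acid), O=C(OO)c1cccc(Cl)c1
Why: Baeyer–Villiger oxidation, in which the electron-rich aryl group migrates in the Criegee adduct to give the formate, which mild methanolysis cleaves to the phenol.

Step 3
Reactants: 5 3,5-dimethoxy-4-(3,4,5-trimethoxyphenoxy)phenol; 6 2-bromo-3,4,5-trimethoxybenzaldehyde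
Product: 7 3,4,5-trimethoxy-2-[3,5-dimethoxy-4-(3,4,5-trimethoxyphenoxy)phenoxy]benzaldehyde
Conditions: CuI (10 mol %), picolinic acid (20 mol %), K3PO4, DMSO, 90 °C, Ar
Reagents that add atoms: none
Why: Ullmann diaryl ether coupling, in which the ortho-formyl group activates the C–Br bond and phenol 5 has no ortho substituent.

Step 4
Reactants: 7 3,4,5-trimethoxy-2-[3,5-dimethoxy-4-(3,4,5-trimethoxyphenoxy)phenoxy]benzaldehyde
Product: 9 3,4,5-trimethoxy-2-[3,5-dimethoxy-4-(3,4,5-trimethoxyphenoxy)phenoxy]phenol, via aryl formate 8 (not isolated)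
Conditions: mCPBA, CH2Cl2, 0 °C to rt; then K2CO3, MeOH, rt
Reagents that add atoms: mCPBA (3-chloroperoxybenzoic acid), O=C(OO)c1cccc(Cl)c1
Why: Baeyer–Villiger oxidation of an aldehyde with ortho-aryloxy and para-methoxy donors, so aryl migration to the formate should win over hydride migration; methanolysis then frees the D1 hydroxyl.

Step 5
Reactants: 9 3,4,5-trimethoxy-2-[3,5-dimethoxy-4-(3,4,5-trimethoxyphenoxy)phenoxy]phenol
Product: 10 2-{3,4,5-trimethoxy-2-[3,5-dimethoxy-4-(3,4,5-trimethoxyphenoxy)phenoxy]phenoxy}acetic acid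
Conditions: NaH (2.5 equiv), BrCH2CO2H, THF–DMF, 0 to 50 °C; then aq HCl
Reagents that add atoms: bromoacetic acid, OC(=O)CBr
Why: Williamson etherification of the sodium phenoxide with sodium bromoacetate, an unhindered primary SN2 electrophile, the single phenol being the only nucleophilic site.

Step 6
Reactants: 10 2-{3,4,5-trimethoxy-2-[3,5-dimethoxy-4-(3,4,5-trimethoxyphenoxy)phenoxy]phenoxy}acetic acid
Product: 11 2-{3,4,5-trimethoxy-2-[3,5-dimethoxy-4-(3,4,5-trimethoxyphenoxy)phenoxy]phenoxy}acetyl chloride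
Conditions: (COCl)2, DMF (cat.), CH2Cl2, 0 °C to rt; evaporate, use crude at once
Reagents that add atoms: oxalyl chloride, ClC(=O)C(=O)Cl
Why: Acid chloride formation through the chloroiminium catalyst, run without a Lewis acid and at low temperature so that the electron-rich ring D is not acylated.

Step 7
Reactants: 11 2-{3,4,5-trimethoxy-2-[3,5-dimethoxy-4-(3,4,5-trimethoxyphenoxy)phenoxy]phenoxy}acetyl chloride; 12 ethoxyacetylene
Product: 14 racemic 3-ethoxy-4-{3,4,5-trimethoxy-2-[3,5-dimethoxy-4-(3,4,5-trimethoxyphenoxy)phenoxy]phenoxy}cyclobut-2-en-1-one, via aryloxyketene 13 (not isolated)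
Conditions: 12 (4 equiv), Et3N (1.1 equiv), CH2Cl2, slow addition of 11, 0 °C to rt
Reagents that add atoms: none
Why: Dehydrochlorination gives the aryloxyketene, which undergoes ketene–alkyne [2+2] cycloaddition with the ynol ether, its nucleophilic CH terminus bonding to the ketene carbonyl carbon; the new stereocentre C4 forms as the racemate and is left uncontrolled because step 13 destroys it.

Step 8
Reactants: 15 5-bromo-1,2,3-trimethoxybenzene
Product: 16 6-bromo-2,3,4-trimethoxybenzaldehyde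
Conditions: Cl2CHOMe, TiCl4, CH2Cl2, 0 °C; then H2O
Reagents that add atoms: dichloromethyl methyl ether, COC(Cl)Cl; water, O
Why: Rieche formylation, an electrophilic aromatic substitution in which the two free positions are equivalent and each is ortho and para to a methoxy group, so only one aldehyde can form.

Step 9
Reactants: 16 6-bromo-2,3,4-trimethoxybenzaldehyde; 17 2,4,6-trimethoxyphenol
Product: 18 2,3,4-trimethoxy-6-(2,4,6-trimethoxyphenoxy)benzaldehyde
Conditions: CuI (10 mol %), picolinic acid (20 mol %), K3PO4, DMSO, 100 °C, Ar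
Reagents that add atoms: none
Why: Ullmann diaryl ether coupling with a ligand system suited to 2,6-disubstituted phenols, the bromide being activated by the ortho-formyl group and hindered on one side only.

Step 10
Reactants: 18 2,3,4-trimethoxy-6-(2,4,6-trimethoxyphenoxy)benzaldehyde
Product: 20 2,3,4-trimethoxy-6-(2,4,6-trimethoxyphenoxy)phenol, via aryl formate 19 (not isolated)
Conditions: mCPBA (1.2 equiv), CH2Cl2, 0 °C; then K2CO3, MeOH, rt
Reagents that add atoms: mCPBA (3-chloroperoxybenzoic acid), O=C(OO)c1cccc(Cl)c1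
Why: Baeyer–Villiger oxidation of a 2,6-dioxygenated benzaldehyde, which should be fast enough at 0 °C with a small excess of peracid to leave the electron-rich ring A untouched; methanolysis then frees the B6 hydroxyl.

Step 11
Reactants: 20 2,3,4-trimethoxy-6-(2,4,6-trimethoxyphenoxy)phenol; 21 trichloroethylene
Product: 22 1-[(E)-1,2-dichlorovinyloxy]-2,3,4-trimethoxy-6-(2,4,6-trimethoxyphenoxy)benzene
Conditions: K2CO3, DMF, 70 °C
Reagents that add atoms: none
Why: Base converts trichloroethylene into dichloroacetylene, and anti addition of the phenoxide to this small electrophile gives the (E)-dichlorovinyl ether even at the doubly ortho-substituted B6 oxygen.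

Step 12
Reactants: 22 1-[(E)-1,2-dichlorovinyloxy]-2,3,4-trimethoxy-6-(2,4,6-trimethoxyphenoxy)benzene
Product: 25 1-(ethynyloxy)-2,3,4-trimethoxy-6-(2,4,6-trimethoxyphenoxy)benzene, via chloroalkynyl ether 23 (not isolated), via lithium acetylide 24 (not isolated)
Conditions: n-BuLi (2.5 equiv), THF, −78 to −40 °C; then H2O, −78 °C to rt; use soon after isolation
Reagents that add atoms: none
Why: Elimination of HCl gives the chloroalkyne, lithium–chlorine exchange gives the acetylide and protonation gives the terminal ynol ether, a sequence that should outrun ring lithiation at −78 °C.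

Step 13
Reactants: 14 racemic 3-ethoxy-4-{3,4,5-trimethoxy-2-[3,5-dimethoxy-4-(3,4,5-trimethoxyphenoxy)phenoxy]phenoxy}cyclobut-2-en-1-one; 25 1-(ethynyloxy)-2,3,4-trimethoxy-6-(2,4,6-trimethoxyphenoxy)benzene
Product: 30 3-ethoxy-5-[2,3,4-trimethoxy-6-(2,4,6-trimethoxyphenoxy)phenoxy]-2-{3,4,5-trimethoxy-2-[3,5-dimethoxy-4-(3,4,5-trimethoxyphenoxy)phenoxy]phenoxy}phenol, via vinylketene 26 (not isolated), via vinylcyclobutenone 27 (not isolated), via dienylketene 28 (not isolated), via cyclohexadienone 29 (not isolated)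
Conditions: 25 (1.5 equiv), PhMe, 80 °C then 110 °C, Ar
Reagents that add atoms: none
Why: Heat opens cyclobutenone 14 by 4π conrotatory cleavage (aryloxy group turning outward) to vinylketene 26, whose ketene C=C adds ynol ether 25 by [2+2] cycloaddition to give vinylcyclobutenone 27; a second 4π opening gives dienylketene 28, which closes to cyclohexadienone 29 and tautomerises to phenol 30. The closest known reaction type is the Danheiser benzannulation of cyclobutenones with alkoxyacetylenes, here with an aryl ynol ether as the ketenophile. Ring C closes as a six-membered carbocycle by thermal 6π disrotatory electrocyclisation, which makes C3–C4 after the [2+2] step has made C2–C3 and C6–C1. No stereocentre remains, because the sp3 centres of 27 and 29 are lost on ring opening and on enolisation to the arene. The step needs regioselectivity in the [2+2] addition, and the polarisation of the ynol ether should secure it: the nucleophilic CH terminus bonds to the ketene carbonyl carbon, so the carbon bearing the ring B oxygen becomes C1, para to C4 with the ring D oxygen. The excess of 25 should keep the vinylketene from dimerising and from acylating the product phenol.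

Step 14
Reactants: 30 3-ethoxy-5-[2,3,4-trimethoxy-6-(2,4,6-trimethoxyphenoxy)phenoxy]-2-{3,4,5-trimethoxy-2-[3,5-dimethoxy-4-(3,4,5-trimethoxyphenoxy)phenoxy]phenoxy}phenol
Product: 31 CNP0218077.0, 5-[2,3,4-trihydroxy-6-(2,4,6-trihydroxyphenoxy)phenoxy]-2-{3,4,5-trihydroxy-2-[3,5-dihydroxy-4-(3,4,5-trihydroxyphenoxy)phenoxy]phenoxy}benzene-1,3-diol
Conditions: BBr3 (excess, about 3 equiv per ether), CH2Cl2, −78 °C to rt; then H2O, 0 °C; work-up and reversed-phase purification under Ar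
Reagents that add atoms: none
Why: Lewis acid ether cleavage, in which each alkyl aryl ether oxygen binds boron and bromide attacks the methyl or ethyl carbon, whereas the five diaryl ethers offer no sp3 carbon and should stay intact.

**Compound list**

1 | 3,4,5-trimethoxyphenol | COc1cc(O)cc(OC)c1OC | starting material
2 | 4-bromo-3,5-dimethoxybenzaldehyde | COc1cc(C=O)cc(OC)c1Br | starting material
3 | 3,5-dimethoxy-4-(3,4,5-trimethoxyphenoxy)benzaldehyde | COc1cc(C=O)cc(OC)c1Oc1cc(OC)c(OC)c(OC)c1 | intermediate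
4 | 3,5-dimethoxy-4-(3,4,5-trimethoxyphenoxy)phenyl formate | COc1cc(OC=O)cc(OC)c1Oc1cc(OC)c(OC)c(OC)c1 | intermediate
5 | 3,5-dimethoxy-4-(3,4,5-trimethoxyphenoxy)phenol (rings E–F phenol) | COc1cc(O)cc(OC)c1Oc1cc(OC)c(OC)c(OC)c1 | intermediate
6 | 2-bromo-3,4,5-trimethoxybenzaldehyde | COc1cc(C=O)c(Br)c(OC)c1OC | starting material
7 | 3,4,5-trimethoxy-2-[3,5-dimethoxy-4-(3,4,5-trimethoxyphenoxy)phenoxy]benzaldehyde | COc1cc(C=O)c(Oc2cc(OC)c(Oc3cc(OC)c(OC)c(OC)c3)c(OC)c2)c(OC)c1OC | intermediate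
8 | 3,4,5-trimethoxy-2-[3,5-dimethoxy-4-(3,4,5-trimethoxyphenoxy)phenoxy]phenyl formate | COc1cc(OC=O)c(Oc2cc(OC)c(Oc3cc(OC)c(OC)c(OC)c3)c(OC)c2)c(OC)c1OC | intermediate
9 | 3,4,5-trimethoxy-2-[3,5-dimethoxy-4-(3,4,5-trimethoxyphenoxy)phenoxy]phenol (rings D–E–F phenol) | COc1cc(O)c(Oc2cc(OC)c(Oc3cc(OC)c(OC)c(OC)c3)c(OC)c2)c(OC)c1OC | intermediate
10 | 2-{3,4,5-trimethoxy-2-[3,5-dimethoxy-4-(3,4,5-trimethoxyphenoxy)phenoxy]phenoxy}acetic acid | COc1cc(OCC(=O)O)c(Oc2cc(OC)c(Oc3cc(OC)c(OC)c(OC)c3)c(OC)c2)c(OC)c1OC | intermediate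
11 | 2-{3,4,5-trimethoxy-2-[3,5-dimethoxy-4-(3,4,5-trimethoxyphenoxy)phenoxy]phenoxy}acetyl chloride | COc1cc(OCC(=O)Cl)c(Oc2cc(OC)c(Oc3cc(OC)c(OC)c(OC)c3)c(OC)c2)c(OC)c1OC | intermediate
12 | ethoxyacetylene | C#COCC | starting material
13 | {3,4,5-trimethoxy-2-[3,5-dimethoxy-4-(3,4,5-trimethoxyphenoxy)phenoxy]phenoxy}ketene | COc1cc(OC=C=O)c(Oc2cc(OC)c(Oc3cc(OC)c(OC)c(OC)c3)c(OC)c2)c(OC)c1OC | intermediate
14 | racemic 3-ethoxy-4-{3,4,5-trimethoxy-2-[3,5-dimethoxy-4-(3,4,5-trimethoxyphenoxy)phenoxy]phenoxy}cyclobut-2-en-1-one | CCOC1=CC(=O)C1Oc1cc(OC)c(OC)c(OC)c1Oc1cc(OC)c(Oc2cc(OC)c(OC)c(OC)c2)c(OC)c1 | intermediate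
15 | 5-bromo-1,2,3-trimethoxybenzene | COc1cc(Br)cc(OC)c1OC | starting material
16 | 6-bromo-2,3,4-trimethoxybenzaldehyde | COc1cc(Br)c(C=O)c(OC)c1OC | intermediate
17 | 2,4,6-trimethoxyphenol | COc1cc(OC)c(O)c(OC)c1 | starting material
18 | 2,3,4-trimethoxy-6-(2,4,6-trimethoxyphenoxy)benzaldehyde | COc1cc(OC)c(Oc2cc(OC)c(OC)c(OC)c2C=O)c(OC)c1 | intermediate
19 | 2,3,4-trimethoxy-6-(2,4,6-trimethoxyphenoxy)phenyl formate | COc1cc(OC)c(Oc2cc(OC)c(OC)c(OC)c2OC=O)c(OC)c1 | intermediate
20 | 2,3,4-trimethoxy-6-(2,4,6-trimethoxyphenoxy)phenol (rings A–B phenol) | COc1cc(OC)c(Oc2cc(OC)c(OC)c(OC)c2O)c(OC)c1 | intermediate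
21 | trichloroethylene | ClC=C(Cl)Cl | starting material
22 | 1-[(E)-1,2-dichlorovinyloxy]-2,3,4-trimethoxy-6-(2,4,6-trimethoxyphenoxy)benzene | COc1cc(OC)c(Oc2cc(OC)c(OC)c(OC)c2O/C(Cl)=C\Cl)c(OC)c1 | intermediate
23 | 1-(chloroethynyloxy)-2,3,4-trimethoxy-6-(2,4,6-trimethoxyphenoxy)benzene | COc1cc(OC)c(Oc2cc(OC)c(OC)c(OC)c2OC#CCl)c(OC)c1 | intermediate
24 | lithium acetylide of 25 | COc1cc(OC)c(Oc2cc(OC)c(OC)c(OC)c2OC#C[Li])c(OC)c1 | intermediate
25 | 1-(ethynyloxy)-2,3,4-trimethoxy-6-(2,4,6-trimethoxyphenoxy)benzene | COc1cc(OC)c(Oc2cc(OC)c(OC)c(OC)c2OC#C)c(OC)c1 | intermediate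
26 | (Z)-3-ethoxy-4-(rings D–E–F aryloxy)buta-1,3-dien-1-one (vinylketene) | CCO/C(C=C=O)=C\Oc1cc(OC)c(OC)c(OC)c1Oc1cc(OC)c(Oc2cc(OC)c(OC)c(OC)c2)c(OC)c1 | intermediate
27 | racemic 3-(rings A–B aryloxy)-4-[(Z)-1-ethoxy-2-(rings D–E–F aryloxy)vinyl]cyclobut-2-en-1-one | CCO/C(=C\Oc1cc(OC)c(OC)c(OC)c1Oc1cc(OC)c(Oc2cc(OC)c(OC)c(OC)c2)c(OC)c1)C1C(=O)C=C1Oc1c(OC)c(OC)c(OC)cc1Oc1c(OC)cc(OC)cc1OC | intermediate
28 | 3-(rings A–B aryloxy)-5-ethoxy-6-(rings D–E–F aryloxy)hexa-1,3,5-trien-1-one (dienylketene, ketenyl and alkenyl groups cis on the central double bond) | CCO/C(=C\Oc1cc(OC)c(OC)c(OC)c1Oc1cc(OC)c(Oc2cc(OC)c(OC)c(OC)c2)c(OC)c1)/C=C(\C=C=O)Oc1c(OC)c(OC)c(OC)cc1Oc1c(OC)cc(OC)cc1OC | intermediate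
29 | racemic 3-(rings A–B aryloxy)-5-ethoxy-6-(rings D–E–F aryloxy)cyclohexa-2,4-dien-1-one | CCOC1=CC(Oc2c(OC)c(OC)c(OC)cc2Oc2c(OC)cc(OC)cc2OC)=CC(=O)C1Oc1cc(OC)c(OC)c(OC)c1Oc1cc(OC)c(Oc2cc(OC)c(OC)c(OC)c2)c(OC)c1 | intermediate
30 | 3-ethoxy-5-[2,3,4-trimethoxy-6-(2,4,6-trimethoxyphenoxy)phenoxy]-2-{3,4,5-trimethoxy-2-[3,5-dimethoxy-4-(3,4,5-trimethoxyphenoxy)phenoxy]phenoxy}phenol (hexamer, ring C as 3-hydroxy-5-ethoxy ring) | COc1cc(OC)c(Oc2cc(OC)c(OC)c(OC)c2Oc2cc(O)c(Oc3cc(OC)c(OC)c(OC)c3Oc3cc(OC)c(Oc4cc(OC)c(OC)c(OC)c4)c(OC)c3)c(OCC)c2)c(OC)c1 | intermediate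
31 | CNP0218077.0, 5-[2,3,4-trihydroxy-6-(2,4,6-trihydroxyphenoxy)phenoxy]-2-{3,4,5-trihydroxy-2-[3,5-dihydroxy-4-(3,4,5-trihydroxyphenoxy)phenoxy]phenoxy}benzene-1,3-diol | Oc1cc(O)c(Oc2cc(O)c(O)c(O)c2Oc2cc(O)c(Oc3cc(O)c(O)c(O)c3Oc3cc(O)c(Oc4cc(O)c(O)c(O)c4)c(O)c3)c(O)c2)c(O)c1 | target

**Step count and risks**

Total step count: 14. Longest linear sequence: 9 steps (steps 1 to 7, then 13 and 14).

Steps most likely to fail:

1. Step 13. The terminal aryl ynol ether may oligomerise at the temperature needed to open the alkoxy-stabilised cyclobutenone. The vinylketene may dimerise, and 14 may isomerise to its 2-aryloxy isomer, which would give the wrong ring C pattern. The fallback gives up the benzannulation and builds rings C, B and A one at a time by the Ullmann and Baeyer–Villiger cycle of steps 1 to 4. It sets out from phenol 9. Coupling of 9 with bromide 2 (CuI, picolinic acid, K3PO4, DMSO) should give the rings C–F tetramer aldehyde F1. Oxidation with mCPBA should give the tetramer formate F2, and methanolysis the tetramer phenol F3 with a free C1 hydroxyl. Coupling of F3 with bromide 6 should give the rings B–F pentamer aldehyde F4, which through the pentamer formate F5 should give the pentamer phenol F6 with a free B1 hydroxyl. A last coupling with 2 should give the hexamer aldehyde F7, and oxidation through the hexamer formate F8 the hexamer phenol F9, which has a free hydroxyl at position 4 of ring A and fifteen methyl ethers. BBr3 under the conditions of step 14 then cleaves all the methyl ethers, and the fallback comes back to the route at 31.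

2. Step 12. The terminal ynol ether may hydrate or oligomerise during aqueous work-up, concentration and chromatography, and excess n-BuLi may lithiate the electron-rich rings. The fallback sets out from 22 and keeps the elimination and exchange sequence, but the acetylide 24 is quenched with Me3SiCl in place of water. This should give the C-silylated ynol ether, 1-[(trimethylsilyl)ethynyloxy]-2,3,4-trimethoxy-6-(2,4,6-trimethoxyphenoxy)benzene F10, which can be chromatographed and stored. Brief treatment with K2CO3 in MeOH at 0 °C just before step 13 removes the silyl group and comes back to the route at 25.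

3. Step 14. Cleavage of fifteen ethers may stop short, and the pyrogallol-type rings of the free polyphenol may oxidise in air during isolation. The fallback sets out from 30. After the BBr3 treatment and quench the crude polyphenol is not purified but acetylated with Ac2O in pyridine to the hexadecaacetate F11, which is air-stable and can be separated on silica from partly dealkylated material. Deacetylation in degassed methanolic HCl under Ar then comes back to the route at 31.

**Further compounds**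

F1 | step 13 | 3,5-dimethoxy-4-{3,4,5-trimethoxy-2-[3,5-dimethoxy-4-(3,4,5-trimethoxyphenoxy)phenoxy]phenoxy}benzaldehyde (rings C–F tetramer aldehyde) | COc1cc(C=O)cc(OC)c1Oc1cc(OC)c(OC)c(OC)c1Oc1cc(OC)c(Oc2cc(OC)c(OC)c(OC)c2)c(OC)c1
F2 | step 13 | formate of the tetramer phenol | COc1cc(OC=O)cc(OC)c1Oc1cc(OC)c(OC)c(OC)c1Oc1cc(OC)c(Oc2cc(OC)c(OC)c(OC)c2)c(OC)c1
F3 | step 13 | rings C–F tetramer phenol (C1 hydroxyl free) | COc1cc(O)cc(OC)c1Oc1cc(OC)c(OC)c(OC)c1Oc1cc(OC)c(Oc2cc(OC)c(OC)c(OC)c2)c(OC)c1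
F4 | step 13 | rings B–F pentamer aldehyde (CHO at B1) | COc1cc(C=O)c(Oc2cc(OC)c(Oc3cc(OC)c(OC)c(OC)c3Oc3cc(OC)c(Oc4cc(OC)c(OC)c(OC)c4)c(OC)c3)c(OC)c2)c(OC)c1OC
F5 | step 13 | formate of the pentamer phenol | COc1cc(OC=O)c(Oc2cc(OC)c(Oc3cc(OC)c(OC)c(OC)c3Oc3cc(OC)c(Oc4cc(OC)c(OC)c(OC)c4)c(OC)c3)c(OC)c2)c(OC)c1OC
F6 | step 13 | rings B–F pentamer phenol (B1 hydroxyl free) | COc1cc(O)c(Oc2cc(OC)c(Oc3cc(OC)c(OC)c(OC)c3Oc3cc(OC)c(Oc4cc(OC)c(OC)c(OC)c4)c(OC)c3)c(OC)c2)c(OC)c1OC
F7 | step 13 | hexamer aldehyde (CHO at position 4 of ring A) | COc1cc(C=O)cc(OC)c1Oc1cc(OC)c(OC)c(OC)c1Oc1cc(OC)c(Oc2cc(OC)c(OC)c(OC)c2Oc2cc(OC)c(Oc3cc(OC)c(OC)c(OC)c3)c(OC)c2)c(OC)c1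
F8 | step 13 | formate of the hexamer phenol | COc1cc(OC=O)cc(OC)c1Oc1cc(OC)c(OC)c(OC)c1Oc1cc(OC)c(Oc2cc(OC)c(OC)c(OC)c2Oc2cc(OC)c(Oc3cc(OC)c(OC)c(OC)c3)c(OC)c2)c(OC)c1
F9 | step 13 | hexamer phenol (hydroxyl free at position 4 of ring A, fifteen methyl ethers) | COc1cc(O)cc(OC)c1Oc1cc(OC)c(OC)c(OC)c1Oc1cc(OC)c(Oc2cc(OC)c(OC)c(OC)c2Oc2cc(OC)c(Oc3cc(OC)c(OC)c(OC)c3)c(OC)c2)c(OC)c1
F10 | step 12 | 1-[(trimethylsilyl)ethynyloxy]-2,3,4-trimethoxy-6-(2,4,6-trimethoxyphenoxy)benzene | COc1cc(OC)c(Oc2cc(OC)c(OC)c(OC)c2OC#C[Si](C)(C)C)c(OC)c1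
F11 | step 14 | hexadecaacetate of 31 | CC(=O)Oc1cc(OC(C)=O)c(Oc2cc(OC(C)=O)c(OC(C)=O)c(OC(C)=O)c2Oc2cc(OC(C)=O)c(Oc3cc(OC(C)=O)c(OC(C)=O)c(OC(C)=O)c3Oc3cc(OC(C)=O)c(Oc4cc(OC(C)=O)c(OC(C)=O)c(OC(C)=O)c4)c(OC(C)=O)c3)c(OC(C)=O)c2)c(OC(C)=O)c1
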